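**Retrosynthetic overview**
1. The strategy rests on the lactone carbonyl C1, which lies between the ring oxygen and the alkene carbon C2 of the exocyclic (E)-C2=CH–aryl unit. C1 is removed as CO, which opens the α-arylidene-γ-butyrolactone to an (R)-2-benzyl-4-aryl-but-3-yn-1-ol; syn addition of H and the acyl carbon across the aryl alkyne places H cis to C1 and the aryl group cis to C3.
2. The aryl–alkyne bond is cut next (Sonogashira) into a silyl-protected 4-bromo-2,6-dimethoxyphenol and a chiral terminal alkyne, whose terminal carbon comes from one-carbon homologation of an α-branched aldehyde.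
3. The single stereocentre C3 and the C3–C4 bond go back to an auxiliary-controlled hydroxymethylation of an N-(3-arylpropanoyl)oxazolidinone.
4. Ring order: both benzene rings are bought; the butyrolactone is the only ring made and is closed in the penultimate step by the carbonylation.

Key step: step 10

Remark: lactone numbering used throughout is C1 (C=O), C2 (alkene carbon), C3 (stereocentre, R), C4 (OCH2); the carbonylation is assumed to be run in a pressure vessel.

Step 1
Reactants: 1 3-(3,4,5-trimethoxyphenyl)propanoic acid; 2 (R)-4-benzyloxazolidin-2-one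
Product: 4 (R)-4-benzyl-3-[3-(3,4,5-trimethoxyphenyl)propanoyl]oxazolidin-2-one, via mixed pivalic anhydride 3 (not isolated)
Conditions: PivCl, Et3N, THF, −20 °C; then LiCl, 2, −20 °C → rt
Reagents that add atoms: none
Why: N-acylation of the oxazolidinone through a mixed pivalic anhydride, in which the LiCl/Et3N-activated oxazolidinone attacks the unhindered carbonyl of 3 so that only the arylpropanoyl group is transferred.

Step 2
Reactants: 4 (R)-4-benzyl-3-[3-(3,4,5-trimethoxyphenyl)propanoyl]oxazolidin-2-one; 5 1,3,5-trioxane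
Product: 7 (R)-4-benzyl-3-[(S)-2-(hydroxymethyl)-3-(3,4,5-trimethoxyphenyl)propanoyl]oxazolidin-2-one, via titanium enolate 6 (not isolated)
Conditions: TiCl4, i-Pr2NEt, CH2Cl2, 0 °C; then 5, TiCl4, 0 °C; aq. NH4Cl
Reagents that add atoms: none
Why: Auxiliary-controlled hydroxymethylation (aldol-type addition of a chelated titanium enolate to Lewis-acid-activated formaldehyde released from trioxane): the (R)-benzyl group shields one face of the Z enolate 6, CH2OH enters from the opposite face, and the new centre should be S, which becomes the R centre C3 of the lactone once the imide carbonyl carbon has become C2.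

Step 3
Reactants: 7 (R)-4-benzyl-3-[(S)-2-(hydroxymethyl)-3-(3,4,5-trimethoxyphenyl)propanoyl]oxazolidin-2-one
Product: 8 (R)-4-benzyl-3-[(S)-2-{[(tert-butyldimethylsilyl)oxy]methyl}-3-(3,4,5-trimethoxyphenyl)propanoyl]oxazolidin-2-one
Conditions: TBSCl, imidazole, DMF, 0 °C → rt
Reagents that add atoms: tert-butyldimethylsilyl chloride, CC(C)(C)[Si](C)(C)Cl
Why: Standard silylation of a primary alcohol (silyl chloride/imidazole), which leaves the imide and the α-centre untouched.

Step 4
Reactants: 8 (R)-4-benzyl-3-[(S)-2-{[(tert-butyldimethylsilyl)oxy]methyl}-3-(3,4,5-trimethoxyphenyl)propanoyl]oxazolidin-2-one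
Product: 9 (R)-3-[(tert-butyldimethylsilyl)oxy]-2-(3,4,5-trimethoxybenzyl)propan-1-ol
Conditions: LiBH4, MeOH (1 equiv.), THF, 0 °C
Reagents that add atoms: none
Why: Reductive cleavage of the N-acyl oxazolidinone by lithium borohydride at the exocyclic carbonyl; hydride conditions do not enolise the α-centre, the silyl ether survives and auxiliary 2 is released for recovery.

Step 5
Reactants: 9 (R)-3-[(tert-butyldimethylsilyl)oxy]-2-(3,4,5-trimethoxybenzyl)propan-1-ol
Product: 10 (S)-3-[(tert-butyldimethylsilyl)oxy]-2-(3,4,5-trimethoxybenzyl)propanal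
Conditions: Dess–Martin periodinane, NaHCO3, CH2Cl2, 0 °C → rt; used crude
Reagents that add atoms: none
Why: Dess–Martin oxidation under bicarbonate buffering is neutral and fast, so the epimerisable α-branched β-silyloxy aldehyde should form without racemisation or β-elimination and is taken on directly.

Step 6
Reactants: 10 (S)-3-[(tert-butyldimethylsilyl)oxy]-2-(3,4,5-trimethoxybenzyl)propanal; 11 dimethyl (1-diazo-2-oxopropyl)phosphonate
Product: 13 (R)-tert-butyldimethyl{[2-(3,4,5-trimethoxybenzyl)but-3-yn-1-yl]oxy}silane, via diazoalkene 12 (not isolated)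
Conditions: K2CO3, MeOH, 0 °C → rt
Reagents that add atoms: none
Why: Ohira–Bestmann (Seyferth–Gilbert) homologation: methanolysis of 11 releases the diazomethylphosphonate anion, which olefinates the aldehyde to diazoalkene 12; loss of N2 and a 1,2-hydrogen shift give the terminal alkyne, and the mild carbonate base at low temperature should leave the adjacent stereocentre intact.

Step 7
Reactants: 14 4-bromo-2,6-dimethoxyphenol
Product: 15 (4-bromo-2,6-dimethoxyphenoxy)triisopropylsilane
Conditions: TIPSCl, imidazole, DMF, rt → 40 °C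
Reagents that add atoms: triisopropylsilyl chloride, CC(C)[Si](Cl)(C(C)C)C(C)C
Why: Silylation of the phenol (silyl chloride/imidazole); the bulky triisopropylsilyl group is chosen so that the aryl silyl ether outlasts the later acidic cleavage of the alkyl silyl ether.

Step 8
Reactants: 13 (R)-tert-butyldimethyl{[2-(3,4,5-trimethoxybenzyl)but-3-yn-1-yl]oxy}silane; 15 (4-bromo-2,6-dimethoxyphenoxy)triisopropylsilane
Product: 16 (R)-{4-[4-[(tert-butyldimethylsilyl)oxy]-3-(3,4,5-trimethoxybenzyl)but-1-yn-1-yl]-2,6-dimethoxyphenoxy}triisopropylsilane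
Conditions: Pd(PhCN)2Cl2 (3 mol%), [HP(t-Bu)3]BF4 (6 mol%), CuI (2 mol%), i-Pr2NH, dioxane, rt, degassed
Reagents that add atoms: none
Why: Sonogashira coupling; the bulky electron-rich phosphine lets the electron-rich aryl bromide undergo oxidative addition at room temperature, and the secondary amine base is too weak to isomerise the propargylic centre to an allene.

Step 9
Reactants: 16 (R)-{4-[4-[(tert-butyldimethylsilyl)oxy]-3-(3,4,5-trimethoxybenzyl)but-1-yn-1-yl]-2,6-dimethoxyphenoxy}triisopropylsilane
Product: 17 (R)-4-{3,5-dimethoxy-4-[(triisopropylsilyl)oxy]phenyl}-2-(3,4,5-trimethoxybenzyl)but-3-yn-1-ol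
Conditions: CSA (cat.), MeOH/CH2Cl2, 0 °C
Reagents that add atoms: none
Why: Acid-catalysed methanolysis of silyl ethers (selective desilylation) is far faster for the unhindered primary alkyl ether than for the hindered, less basic aryl triisopropylsilyl ether, so only the hydroxymethyl group is unmasked.

Step 10
Reactants: 17 (R)-4-{3,5-dimethoxy-4-[(triisopropylsilyl)oxy]phenyl}-2-(3,4,5-trimethoxybenzyl)but-3-yn-1-ol; 18 carbon monoxide
Product: 19 (R,E)-3-{3,5-dimethoxy-4-[(triisopropylsilyl)oxy]benzylidene}-4-(3,4,5-trimethoxybenzyl)dihydrofuran-2(3H)-one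
Conditions: PdCl2(PPh3)2 (5 mol%), SnCl2 (5 mol%), CO (ca. 7 bar), MeCN, 75 °C
Reagents that add atoms: none
Why: The primary hydroxyl and CO should give a palladium(II) alkoxycarbonyl that adds across the tethered alkyne in a syn fashion, and the resulting vinyl–palladium bond is cleaved with retention by the proton released in the first event; a hydride cycle (syn hydropalladation, CO insertion, lactonisation) would converge on the same product. The closest known reaction type is the palladium-catalysed cyclocarbonylation of but-3-yn-1-ols to α-alkylidene-γ-butyrolactones. The butyrolactone closes in the 5-exo-dig mode, because the endo alternative would place the acyl carbon and C3 trans on an endocyclic alkene of a six-membered ring and cannot close. No stereocentre is created; the alkene geometry follows from syn delivery of the acyl group and hydrogen, which leaves H cis to the carbonyl and the aryl group cis to C3 (E), the isomer that is also expected to be the more stable. The step needs acyl attachment at the alkyne carbon next to C3 and an intact propargylic centre: the two-atom CH2O tether secures the first, and the base-free, weakly acidic medium secures the second and spares the aryl silyl ether.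

Step 11
Reactants: 19 (R,E)-3-{3,5-dimethoxy-4-[(triisopropylsilyl)oxy]benzylidene}-4-(3,4,5-trimethoxybenzyl)dihydrofuran-2(3H)-one
Product: 20 (R,E)-3-(4-hydroxy-3,5-dimethoxybenzylidene)-4-(3,4,5-trimethoxybenzyl)dihydrofuran-2(3H)-one (target)
Conditions: TBAF, AcOH (1:1), THF, 0 °C
Reagents that add atoms: none
Why: Fluoride-mediated desilylation of the aryl silyl ether; acetic acid buffers fluoride and the phenoxide, so the γ-acidic allylic C3–H should not be removed and neither epimerisation nor migration of the alkene into the ring is expected.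

**Compound list**
1 | 3-(3,4,5-trimethoxyphenyl)propanoic acid | OC(=O)CCc1cc(OC)c(OC)c(OC)c1 | starting material
2 | (R)-4-benzyloxazolidin-2-one | O=C1N[C@H](Cc2ccccc2)CO1 | starting material
3 | 3-(3,4,5-trimethoxyphenyl)propanoic pivalic anhydride | CC(C)(C)C(=O)OC(=O)CCc1cc(OC)c(OC)c(OC)c1 | intermediate
4 | (R)-4-benzyl-3-[3-(3,4,5-trimethoxyphenyl)propanoyl]oxazolidin-2-one | O=C(CCc1cc(OC)c(OC)c(OC)c1)N1[C@H](Cc2ccccc2)COC1=O | intermediate
5 | 1,3,5-trioxane | C1OCOCO1 | starting material
6 | trichlorotitanium (Z)-enolate of 4 | COc1cc(C/C=C(/N2[C@H](Cc3ccccc3)COC2=O)O[Ti](Cl)(Cl)Cl)cc(OC)c1OC | intermediate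
7 | (R)-4-benzyl-3-[(S)-2-(hydroxymethyl)-3-(3,4,5-trimethoxyphenyl)propanoyl]oxazolidin-2-one | OC[C@@H](C(=O)N1[C@H](Cc2ccccc2)COC1=O)Cc1cc(OC)c(OC)c(OC)c1 | intermediate
8 | (R)-4-benzyl-3-[(S)-2-{[(tert-butyldimethylsilyl)oxy]methyl}-3-(3,4,5-trimethoxyphenyl)propanoyl]oxazolidin-2-one | CC(C)(C)[Si](C)(C)OC[C@@H](C(=O)N1[C@H](Cc2ccccc2)COC1=O)Cc1cc(OC)c(OC)c(OC)c1 | intermediate
9 | (R)-3-[(tert-butyldimethylsilyl)oxy]-2-(3,4,5-trimethoxybenzyl)propan-1-ol | CC(C)(C)[Si](C)(C)OC[C@@H](CO)Cc1cc(OC)c(OC)c(OC)c1 | intermediate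
10 | (S)-3-[(tert-butyldimethylsilyl)oxy]-2-(3,4,5-trimethoxybenzyl)propanal | CC(C)(C)[Si](C)(C)OC[C@@H](C=O)Cc1cc(OC)c(OC)c(OC)c1 | intermediate
11 | dimethyl (1-diazo-2-oxopropyl)phosphonate | CC(=O)C(=[N+]=[N-])P(=O)(OC)OC | starting material
12 | (R)-tert-butyl{[4-diazo-2-(3,4,5-trimethoxybenzyl)but-3-en-1-yl]oxy}dimethylsilane | CC(C)(C)[Si](C)(C)OC[C@@H](C=C=[N+]=[N-])Cc1cc(OC)c(OC)c(OC)c1 | intermediate
13 | (R)-tert-butyldimethyl{[2-(3,4,5-trimethoxybenzyl)but-3-yn-1-yl]oxy}silane | CC(C)(C)[Si](C)(C)OC[C@@H](C#C)Cc1cc(OC)c(OC)c(OC)c1 | intermediate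
14 | 4-bromo-2,6-dimethoxyphenol | COc1cc(Br)cc(OC)c1O | starting material
15 | (4-bromo-2,6-dimethoxyphenoxy)triisopropylsilane | COc1cc(Br)cc(OC)c1O[Si](C(C)C)(C(C)C)C(C)C | intermediate
16 | (R)-{4-[4-[(tert-butyldimethylsilyl)oxy]-3-(3,4,5-trimethoxybenzyl)but-1-yn-1-yl]-2,6-dimethoxyphenoxy}triisopropylsilane | CC(C)(C)[Si](C)(C)OC[C@@H](C#Cc1cc(OC)c(O[Si](C(C)C)(C(C)C)C(C)C)c(OC)c1)Cc1cc(OC)c(OC)c(OC)c1 | intermediate
17 | (R)-4-{3,5-dimethoxy-4-[(triisopropylsilyl)oxy]phenyl}-2-(3,4,5-trimethoxybenzyl)but-3-yn-1-ol | OC[C@@H](C#Cc1cc(OC)c(O[Si](C(C)C)(C(C)C)C(C)C)c(OC)c1)Cc1cc(OC)c(OC)c(OC)c1 | intermediate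
18 | carbon monoxide | [C-]#[O+] | starting material
19 | (R,E)-3-{3,5-dimethoxy-4-[(triisopropylsilyl)oxy]benzylidene}-4-(3,4,5-trimethoxybenzyl)dihydrofuran-2(3H)-one | COc1cc(/C=C2/C(=O)OC[C@@H]2Cc2cc(OC)c(OC)c(OC)c2)cc(OC)c1O[Si](C(C)C)(C(C)C)C(C)C | intermediate
20 | (R,E)-3-(4-hydroxy-3,5-dimethoxybenzylidene)-4-(3,4,5-trimethoxybenzyl)dihydrofuran-2(3H)-one | COc1cc(/C=C2/C(=O)OC[C@@H]2Cc2cc(OC)c(OC)c(OC)c2)cc(OC)c1O | target

**Step count**
Total steps: 11. Longest linear sequence: 10 steps (from 1 through steps 1–6 and 8–11 to 20; step 7 lies on the aryl bromide branch).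

**Steps most likely to fail**

Step 10 (cyclocarbonylation). The aryl-capped internal alkyne may insert too slowly into the palladium alkoxycarbonyl, so that 5-endo hydroalkoxylation to a dihydrofuran or intermolecular ester formation overtakes lactone closure. The fallback separates carbonylation from arylation. It sets out from terminal alkyne 13: acid methanolysis of the silyl ether (CSA, MeOH) should give (R)-2-(3,4,5-trimethoxybenzyl)but-3-yn-1-ol F1, a terminal but-3-yn-1-ol of the kind for which the cyclocarbonylation is best established. Under the same Pd/CO conditions with 18 this should give (R)-3-methylene-4-(3,4,5-trimethoxybenzyl)dihydrofuran-2(3H)-one F2. A Mizoroki–Heck arylation of the exocyclic methylene with aryl bromide 15 (Pd2(dba)3, P(t-Bu)3, Cy2NMe, dioxane) should then give the E arylidene lactone by syn carbopalladation and syn β-hydride elimination from the new benzylic CH2, with the aryl group turned away from the carbonyl. The fallback comes back to the route at 19.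

Step 2 (hydroxymethylation). The Lewis-acid-activated formaldehyde may attack the electron-rich trimethoxyphenyl ring or add more than once, and facial selectivity may erode if the enolate is not fully chelated. The fallback sets out from 4 and avoids the Lewis acid. The sodium enolate (NaHMDS, THF, −78 °C) is alkylated with benzyl chloromethyl ether to give (R)-4-benzyl-3-[(S)-2-[(benzyloxy)methyl]-3-(3,4,5-trimethoxyphenyl)propanoyl]oxazolidin-2-one F3, with the same facial sense (electrophile anti to the auxiliary benzyl group on the chelated Z enolate). Hydrogenolysis of the benzyl ether (H2, Pd/C, EtOAc), possible at this stage because no alkyne or alkene is yet present, comes back to the route at 7.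

Step 6 (alkyne homologation). The α-branched aldehyde may epimerise or undergo β-elimination of the silyloxy group in carbonate/methanol before the olefination takes place. The fallback is a Corey–Fuchs sequence setting out from 10. Non-basic dibromo-olefination (CBr4, PPh3, CH2Cl2, 0 °C) should give (R)-tert-butyl{[4,4-dibromo-2-(3,4,5-trimethoxybenzyl)but-3-en-1-yl]oxy}dimethylsilane F4. Treatment with n-BuLi (2 equiv., THF, −78 °C) and then water converts it into the terminal alkyne, and the fallback comes back to the route at 13.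

**Further compounds**
F1 | step 10 | (R)-2-(3,4,5-trimethoxybenzyl)but-3-yn-1-ol | OC[C@@H](C#C)Cc1cc(OC)c(OC)c(OC)c1
F2 | step 10 | (R)-3-methylene-4-(3,4,5-trimethoxybenzyl)dihydrofuran-2(3H)-one | C=C1C(=O)OC[C@@H]1Cc2cc(OC)c(OC)c(OC)c2
F3 | step 2 | (R)-4-benzyl-3-[(S)-2-[(benzyloxy)methyl]-3-(3,4,5-trimethoxyphenyl)propanoyl]oxazolidin-2-one | O(Cc1ccccc1)C[C@@H](C(=O)N2[C@H](Cc3ccccc3)COC2=O)Cc4cc(OC)c(OC)c(OC)c4
F4 | step 6 | (R)-tert-butyl{[4,4-dibromo-2-(3,4,5-trimethoxybenzyl)but-3-en-1-yl]oxy}dimethylsilane | CC(C)(C)[Si](C)(C)OC[C@@H](C=C(Br)Br)Cc1cc(OC)c(OC)c(OC)c1
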